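**Retrosynthetic overview** (ring A = phloroglucinol ring, ring B = prenylated aryl, ring C = pyranone)
1. Cathayanon I ⇐ its ring-B bis(allyl) ether, by a final Pd-mediated deallylation that keeps acid away from the ortho-prenyl phenols.
2. Key cut of two bonds at once, C4a–C8a (ring A) and O1–C2 (ring C) ⇒ a pyranone-masked epoxy tetraketide, i.e. triacetic acid lactone dianion + an aryl glycidic N-acylpyrrole.
3. (2R,3S)-Glycidic acylpyrrole ⇐ ring-B aldehyde by one-pot Wittig olefination / catalytic asymmetric nucleophilic epoxidation (both stereocentres set here; C-2 is later inverted, C-3 retained).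
4. Ring-B aldehyde ⇐ 2,4-dihydroxybenzaldehyde by double C-prenylation, then O-allylation.
5. Ring order: ring B is bought; oxirane (temporary, step 3); then ring A (Claisen aromatisation) and ring C (epoxide opening) in the same pot in step 4.

Assumption: the SMILES is read as the (2R,3R), 2,3-trans flavanonol, and ylide 5 is taken to be a purchasable catalog reagent.
Abbreviation: Ar = 3,5-bis(3-methylbut-2-en-1-yl)-2,4-bis(prop-2-en-1-yloxy)phenyl.

**Step 1**
Reactants: 1 2,4-dihydroxybenzaldehyde; 2 1-bromo-3-methylbut-2-ene (prenyl bromide)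
Product: 3 2,4-dihydroxy-3,5-bis(3-methylbut-2-en-1-yl)benzaldehyde
Conditions: 2 (2.3 equiv), KOH (10% aq., 3 equiv), 0 °C → rt
Reagents that add atoms: 1-bromo-3-methylbut-2-ene (2), CC(C)=CCBr
Why: Phenoxide C-alkylation (C-prenylation): in water the hydrogen-bonded dianion of 1 reacts on carbon at C-3 and C-5, the only positions ortho/para to both oxygens (C-6 is meta to both), so both prenyl groups enter in one pot; the yield is modest (O-prenyl ethers are separated, mono-prenyl phenols recycled) and no stereocentre is formed.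

**Step 2**
Reactants: 3 2,4-dihydroxy-3,5-bis(3-methylbut-2-en-1-yl)benzaldehyde
Product: 4 3,5-bis(3-methylbut-2-en-1-yl)-2,4-bis(prop-2-en-1-yloxy)benzaldehyde (Ar–CHO)
Conditions: allyl bromide (3 equiv), K2CO3 (4 equiv), DMF, 50 °C
Reagents that add atoms: prop-2-en-1-yl bromide (allyl bromide), C=CCBr
Why: Williamson etherification: both hindered phenoxides are capped by the small, reactive allyl bromide, and allyl ethers survive the ylide, peroxide, amide-base and methoxide steps and come off at the end without acid.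

**Step 3**
Reactants: 4 3,5-bis(3-methylbut-2-en-1-yl)-2,4-bis(prop-2-en-1-yloxy)benzaldehyde; 5 1-(1H-pyrrol-1-yl)-2-(triphenyl-λ5-phosphanylidene)ethan-1-one
Product: 7 {(2R,3S)-3-Ar-oxiran-2-yl}(1H-pyrrol-1-yl)methanone, via enoyl pyrrole 6 (not isolated)
Conditions: 5 (1.0 equiv), toluene, 100 °C; then rt: Sm(O-iPr)3 (10 mol %), (S)-H8-BINOL [(S)-5,5′,6,6′,7,7′,8,8′-octahydro-1,1′-bi-2-naphthol] (10 mol %), t-BuOOH (1.5 equiv, decane), 4 Å MS, THF
Reagents that add atoms: ylide 5, O=C(C=P(c1ccccc1)(c1ccccc1)c1ccccc1)n1cccc1; tert-butyl hydroperoxide, CC(C)(C)OO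
Why: One-pot Wittig olefination / catalytic asymmetric nucleophilic (Weitz–Scheffer-type) epoxidation: the stabilised ylide gives E-enoyl pyrrole 6 plus Ph3P=O, which serves as the achiral ligand of the Sm(O-iPr)3/(S)-H8-BINOL catalyst that adds tert-butylperoxide conjugately to one face of the ketone-like acyl pyrrole, the (S)-ligand (antipode of the one known to give (αS,βR) epoxides in this catalyst class) setting both oxirane centres as (2R,3S), while the electron-rich prenyl and allyl olefins are inert to a nucleophilic oxidant.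

**Step 4**
Reactants: 7 {(2R,3S)-3-Ar-oxiran-2-yl}(1H-pyrrol-1-yl)methanone; 8 4-hydroxy-6-methyl-2H-pyran-2-one (triacetic acid lactone)
Product: 13 (2R,3R)-2-Ar-3,5,7-trihydroxy-2,3-dihydro-4H-chromen-4-one, via dilithiated pyranone 9 (not isolated), via epoxy keto pyranone 10 (not isolated), via triketo ester 11 (not isolated), via epoxy aryl ketone 12 (not isolated)
Conditions: 8 (2.2 equiv), LiN(iPr)2 (4.4 equiv), THF–DMPU, −78 °C; add 7, −78 → −20 °C; then Mg(OMe)2 (8 equiv) in MeOH, −20 → 40 °C, Ar; 1 M HCl to pH 4, 0 °C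
Reagents that add atoms: none
Why: Proposed new method: the methyl carbanion of dianion 9 is C-acylated by the acyl pyrrole to give 10, excess Mg(OMe)2/MeOH opens the 4-hydroxypyranone to triketo ester 11 bound to Mg2+, in which both ketones are enolised so the ester is the only electrophile and the C-6 carbanion closes ring A by Claisen (Dieckmann-type) condensation and aromatises to 12, whose ortho phenoxide then opens the Mg2+-activated oxirane 6-endo at the benzylic carbon with inversion (that carbon becomes C-2 = R, the retained carbinol becomes C-3 = R, 2,3-trans) to close ring C; the closest known reactions are the biomimetic Claisen cyclisation of pyranone-masked 3,5,7-triketo esters to acylphloroglucinols and the cyclisation of 2′-hydroxychalcone epoxides to trans-dihydroflavonols.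

**Step 5**
Reactants: 13 (2R,3R)-2-Ar-3,5,7-trihydroxy-2,3-dihydro-4H-chromen-4-one
Product: 14 Cathayanon I, (2R,3R)-2-[2,4-dihydroxy-3,5-bis(3-methylbut-2-en-1-yl)phenyl]-3,5,7-trihydroxy-2,3-dihydro-4H-chromen-4-one
Conditions: Pd(PPh3)4 (5 mol %), morpholine (10 equiv), THF, rt, Ar
Reagents that add atoms: none
Why: Tsuji–Trost-type deallylation: zerovalent palladium ionises only the two O-allyl aryl ethers to π-allyl complexes that morpholine traps, so the C-prenyl groups, the ketol and both stereocentres are untouched under near-neutral conditions and no acid is present to close chromans onto the ortho-prenyl phenols.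

**Compound list**
1 | 2,4-dihydroxybenzaldehyde | O=Cc1ccc(O)cc1O | starting material
2 | 1-bromo-3-methylbut-2-ene (prenyl bromide) | CC(C)=CCBr | starting material
3 | 2,4-dihydroxy-3,5-bis(3-methylbut-2-en-1-yl)benzaldehyde | O=Cc1cc(CC=C(C)C)c(O)c(CC=C(C)C)c1O | intermediate
4 | 3,5-bis(3-methylbut-2-en-1-yl)-2,4-bis(prop-2-en-1-yloxy)benzaldehyde | O=Cc1cc(CC=C(C)C)c(OCC=C)c(CC=C(C)C)c1OCC=C | intermediate
5 | 1-(1H-pyrrol-1-yl)-2-(triphenyl-λ5-phosphanylidene)ethan-1-one | O=C(C=P(c1ccccc1)(c1ccccc1)c1ccccc1)n1cccc1 | starting material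
6 | (2E)-3-Ar-1-(1H-pyrrol-1-yl)prop-2-en-1-one | O=C(/C=C/c1cc(CC=C(C)C)c(OCC=C)c(CC=C(C)C)c1OCC=C)n1cccc1 | intermediate
7 | {(2R,3S)-3-Ar-oxiran-2-yl}(1H-pyrrol-1-yl)methanone (trans-epoxide) | O=C([C@@H]1O[C@H]1c1cc(CC=C(C)C)c(OCC=C)c(CC=C(C)C)c1OCC=C)n1cccc1 | intermediate
8 | 4-hydroxy-6-methyl-2H-pyran-2-one | Cc1cc(O)cc(=O)o1 | starting material
9 | lithium 6-(lithiomethyl)-2-oxo-2H-pyran-4-olate | [Li]Cc1cc(O[Li])cc(=O)o1 | intermediate
10 | 4-hydroxy-6-{2-[(2R,3S)-3-Ar-oxiran-2-yl]-2-oxoethyl}-2H-pyran-2-one | O=C(Cc1cc(O)cc(=O)o1)[C@@H]1O[C@H]1c1cc(CC=C(C)C)c(OCC=C)c(CC=C(C)C)c1OCC=C | intermediate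
11 | methyl 7-[(2R,3S)-3-Ar-oxiran-2-yl]-3,5,7-trioxoheptanoate | COC(=O)CC(=O)CC(=O)CC(=O)[C@@H]1O[C@H]1c1cc(CC=C(C)C)c(OCC=C)c(CC=C(C)C)c1OCC=C | intermediate
12 | [(2R,3S)-3-Ar-oxiran-2-yl](2,4,6-trihydroxyphenyl)methanone | O=C(c1c(O)cc(O)cc1O)[C@@H]1O[C@H]1c1cc(CC=C(C)C)c(OCC=C)c(CC=C(C)C)c1OCC=C | intermediate
13 | (2R,3R)-2-Ar-3,5,7-trihydroxy-2,3-dihydro-4H-chromen-4-one | CC(C)=CCc1cc([C@H]2Oc3cc(O)cc(O)c3C(=O)[C@@H]2O)c(OCC=C)c(CC=C(C)C)c1OCC=C | intermediate
14 | Cathayanon I | CC(C)=CCc1cc([C@H]2Oc3cc(O)cc(O)c3C(=O)[C@@H]2O)c(O)c(CC=C(C)C)c1O | target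

**Totals:** 5 steps; longest linear sequence 5 steps (1 → 3 → 4 → 7 → 13 → 14).

**Three steps most likely to fail, with fallbacks**

Step 4 (key cascade). Risks: aldol-type closure of 11 to a resorcylate instead of the Claisen mode; 5-exo opening of the oxirane at the α-carbon (benzofuranone) instead of 6-endo; air oxidation of the product phenoxide to the flavonol. The fallback brings ring A in preformed and closes ring C under acid; it sets out from 7 and comes back at 13. Phloroglucinol is converted (NaH, MOMCl, DMF) into 1,3,5-tris(methoxymethoxy)benzene F1. n-BuLi (THF, 0 °C) lithiates it to [2,4,6-tris(methoxymethoxy)phenyl]lithium F2. F2 adds to acyl pyrrole 7 at −78 °C to give [(2R,3S)-3-Ar-oxiran-2-yl][2,4,6-tris(methoxymethoxy)phenyl]methanone F3. HCl (3 M aq.)/MeOH at 40 °C then removes the three MOM groups, and the freed ortho phenol opens the protonated oxirane at the benzylic carbon to give 13. The ring-B phenols stay allylated there, so no chroman can form.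

Step 3 (Wittig/epoxidation). Risks: slow peroxide addition to the electron-rich, hindered enoyl pyrrole; an acid-labile electron-rich aryl oxirane. The fallback uses iminium organocatalysis at the aldehyde oxidation level; it sets out from 4 and comes back at 10. Wittig reaction of 4 with (triphenylphosphoranylidene)acetaldehyde (toluene, 80 °C) gives (2E)-3-Ar-prop-2-enal F4. Epoxidation with H2O2 and 10 mol % (R)-2-{bis[3,5-bis(trifluoromethyl)phenyl][(trimethylsilyl)oxy]methyl}pyrrolidine in CH2Cl2 gives (2R,3S)-3-Ar-oxirane-2-carbaldehyde F5. Aldol addition of dianion 9 (THF, −78 °C) gives 4-hydroxy-6-{2-hydroxy-2-[(2S,3S)-3-Ar-oxiran-2-yl]ethyl}-2H-pyran-2-one F6 as both carbinol epimers, with the same spatial arrangement at the oxirane as in F5 (the C-2 label changes by the CIP rules). Dess–Martin periodinane (NaHCO3, CH2Cl2) oxidises F6 to 10, which is isolated and treated with Mg(OMe)2/MeOH as in the second half of step 4.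

Step 1 (double C-prenylation). Risks: O- versus C-alkylation, mono- and over-prenylation, hence a low yield. The fallback replaces it by halogenation and cross-coupling with full regiocontrol; it sets out from 1 and comes back at 3. NIS (2.1 equiv, MeCN) gives 2,4-dihydroxy-3,5-diiodobenzaldehyde F7. Ac2O/pyridine gives 4-formyl-2,6-diiodo-1,3-phenylene diacetate F8. Double Stille coupling with tributyl(3-methylbut-2-en-1-yl)stannane (Pd(PPh3)4, DMF, 90 °C; coupling at the tin-bearing CH2 gives the linear prenyl groups) gives 4-formyl-2,6-bis(3-methylbut-2-en-1-yl)-1,3-phenylene diacetate F9. K2CO3/MeOH at rt cleaves the acetates to 3.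

**Further compounds**
F1 | step 4 | 1,3,5-tris(methoxymethoxy)benzene | COCOc1cc(OCOC)cc(OCOC)c1
F2 | step 4 | [2,4,6-tris(methoxymethoxy)phenyl]lithium | [Li]c1c(OCOC)cc(OCOC)cc1OCOC
F3 | step 4 | [(2R,3S)-3-Ar-oxiran-2-yl][2,4,6-tris(methoxymethoxy)phenyl]methanone | O=C(c1c(OCOC)cc(OCOC)cc1OCOC)[C@@H]1O[C@H]1c1cc(CC=C(C)C)c(OCC=C)c(CC=C(C)C)c1OCC=C
F4 | step 3 | (2E)-3-Ar-prop-2-enal | O=C/C=C/c1cc(CC=C(C)C)c(OCC=C)c(CC=C(C)C)c1OCC=C
F5 | step 3 | (2R,3S)-3-Ar-oxirane-2-carbaldehyde | O=C[C@@H]1O[C@H]1c1cc(CC=C(C)C)c(OCC=C)c(CC=C(C)C)c1OCC=C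
F6 | step 3 | 4-hydroxy-6-{2-hydroxy-2-[(2S,3S)-3-Ar-oxiran-2-yl]ethyl}-2H-pyran-2-one (both carbinol epimers) | OC(Cc1cc(O)cc(=O)o1)[C@@H]1O[C@H]1c1cc(CC=C(C)C)c(OCC=C)c(CC=C(C)C)c1OCC=C
F7 | step 1 | 2,4-dihydroxy-3,5-diiodobenzaldehyde | O=Cc1cc(I)c(O)c(I)c1O
F8 | step 1 | 4-formyl-2,6-diiodo-1,3-phenylene diacetate | CC(=O)Oc1c(I)cc(C=O)c(OC(C)=O)c1I
F9 | step 1 | 4-formyl-2,6-bis(3-methylbut-2-en-1-yl)-1,3-phenylene diacetate | CC(=O)Oc1c(CC=C(C)C)cc(C=O)c(OC(C)=O)c1CC=C(C)C
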